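| setting | zeta | delta | alpha | flask |
|---|---|---|---|---|
| substrate | 0.023 M | 0.023 M | 0.023 M | 0.023 M |
| enzyme | 2.3 µM | 2.3 µM | 4.6 µM | 2.3 µM |
| added ligand | 1.9 µM | 2.8 µM | 3.8 µM | 3.8 µM |
| remark | run made earlier | run made earlier | run made earlier |  |

| zeta: time / h | zeta: target / % | delta: time / h | delta: target / % | alpha: time / h | alpha: target / % |
|---|---|---|---|---|---|
| 1.33 | 67.9 | 1.33 | 63.6 | 2.00 | 91.1 |
| 3.00 | 87.7 | 3.00 | 86.7 | 5.00 | 98.4 |
| 6.00 | 96.9 | 6.00 | 96.1 | 10.0 | 98.9 |
| 15.0 | 100.4 | 15.0 | 97.9 | 15.0 | 100.3 |

(each reading ± 1 percentage point)

- apparent order in enzyme when 30% of the substrate are converted (percent change of the rate of making target for one percent more enzyme charged)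



- Target is the product followed here, and the question is how its rate at 30% conversion in the flask answers to the enzyme charge.
- Alpha holds twice the enzyme and twice the added ligand of zeta. Alpha shows 91.1% target at 2.00 h. Zeta reaches that reading at about 3.70 h, interpolated on the logarithm of unconverted substrate.
- The scale order s, the percent change of rate for one percent more of both charges, is therefore 0.889, below one. This seems to put the enzyme order below one, yet the reckoning below puts it above.
- The added ligand clears this up. At 1.33 h, zeta shows 67.9% and delta 63.6%, with 1.47 times the added ligand. Comparing the logarithms of unconverted substrate gives a ligand order n_L of −0.302.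
- At fixed substrate and conversion, s is the sum of the two orders. The enzyme order n_E, s minus n_L, is thus 1.19, a reading that carries the scatter of the runs.
- The forecast gives 0.9, lower than this reckoning, and calls the added ligand “a weak inhibitor”.
- The flask gives 1.2.

    enzyme + added ligand ⇌ idle complex, settled at all times (K = 3.40 × 10⁵ /M)
    substrate + enzyme → target + enzyme, rate k2*[substrate]*[enzyme]/(1 + ([substrate]/Km2) + ([target]/Kp2)) (41.1 mM, 8.88 mM, k = 21000 /M/min)

- The reading n_E stands 0.190 above one, with the scatter of the runs, and the flask's own order is 1.2. In the flask, the parking of enzyme with added ligand as idle complex holds back the rate at 30% conversion: without it, that rate is 1.92 times the actual one. At 2.50 h, idle complex, an off-cycle form, holds 47.9% of the enzyme, while 71.0% of the added ligand stays free. More enzyme draws down free ligand, so a larger share of the enzyme stays free. In the simulated run without this parking, part of the reason, the order moves from 1.2 to 1.0, a shift of 0.161.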